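## Retrosynthetic overview

1. The target is traced back to tricyclic ketone 25 through a late C2 oxidation/reduction, desilylation, C5 ketone reduction, acetylation, PMB removal, enol-ether hydrolysis and C1 methylenation.
2. Ketone 25 comes from the open-chain alkynol silyloxyenal 23 in one operation: gold-catalysed closure of a temporary tetrahydrofuran (ring C), then a (4+3) cycloaddition that closes the cyclopentene (ring A) and the cycloheptene (ring B) together.
3. Enabling feature: ring B is a three-carbon unit C10–C1–C2 (ring-fusion CH, the carbon carrying =CH2, the CHOH) joined to a four-carbon unit C3–C4–C5–C6. C5 at the ketone level is γ to the side-chain oxygen on C13, so C5 and O13 can be tied as a cyclic enol ether that locks the diene C3=C4–C5=C6 s-cis, shields one face, and is hydrolysed later.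
4. Enal 23 comes from Sonogashira union of vinyl iodide 11 (chiral-pool C14, chelation-controlled Marshall propargylation for C11/C13) with silyloxydioxin 20 (dioxanone alkylated with the commercial Z-enynol), then a retro-hetero-Diels–Alder reaction.
5. Ring order: ring C (temporary) first, then rings A and B simultaneously; ring C is opened in step 19.

Key step: step 17

Remark (locants used in the text only): hydroazulene C1 (carries =CH2), C2 (allylic CHOH), C3 (CH2), C4 (CH bearing the side chain), C5 (CHOH), C6 and C10 (ring-fusion CH, C6 next to C5), C7 (methyl-bearing sp2 C), C8, C9; side chain C11 (CH with methyl C12), C13 and C14 (the two CHOAc), C15=C16 (isobutenyl).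

Remark (assumption): the dioxane/dioxin carbon that becomes C10 is formed unselectively in 18–22 and is written without configuration, because it becomes sp2 in 23. Acetal 4 is an epimer mixture at the acetal carbon, which is removed in step 4.

## Route

Step 1
Reactants: 1 (R)-2,2-dimethyl-1,3-dioxolane-4-carbaldehyde
Product: 2 (S)-2,2-dimethyl-4-(2-methylprop-1-en-1-yl)-1,3-dioxolane
Conditions: i-PrPPh3I, n-BuLi, THF, −78 → 0 °C
Reagents that add atoms: isopropyltriphenylphosphonium iodide, CC(C)[P+](c1ccccc1)(c1ccccc1)c1ccccc1.[I-]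
Why: Wittig olefination with the non-stabilised isopropylidene ylide installs C15=C16, and the chiral-pool centre (later C14) is untouched at low temperature.

Step 2
Reactants: 2 (S)-2,2-dimethyl-4-(2-methylprop-1-en-1-yl)-1,3-dioxolane
Product: 3 (S)-4-methylpent-3-ene-1,2-diol
Conditions: AcOH/H2O (4:1), 40 °C
Reagents that add atoms: none
Why: Acid-catalysed acetonide hydrolysis under conditions mild enough for the trisubstituted allylic system; no stereocentre is affected.

Step 3
Reactants: 3 (S)-4-methylpent-3-ene-1,2-diol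
Product: 4 (4S)-2-(4-methoxyphenyl)-4-(2-methylprop-1-en-1-yl)-1,3-dioxolane
Conditions: 4-MeOC6H4CH(OMe)2, PPTS (cat.), CH2Cl2, rt
Reagents that add atoms: 4-methoxybenzaldehyde dimethyl acetal, COC(OC)c1ccc(OC)cc1
Why: Acid-catalysed transacetalisation gives the p-methoxybenzylidene acetal of the 1,2-diol.

Step 4
Reactants: 4 (4S)-2-(4-methoxyphenyl)-4-(2-methylprop-1-en-1-yl)-1,3-dioxolane
Product: 5 (S)-2-[(4-methoxybenzyl)oxy]-4-methylpent-3-en-1-ol
Conditions: i-Bu2AlH, CH2Cl2, −78 → 0 °C
Reagents that add atoms: none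
Why: Regioselective reductive acetal opening, in which aluminium binds the less hindered primary oxygen and hydride leaves the PMB group on the secondary oxygen.

Step 5
Reactants: 5 (S)-2-[(4-methoxybenzyl)oxy]-4-methylpent-3-en-1-ol
Product: 6 (S)-2-[(4-methoxybenzyl)oxy]-4-methylpent-3-enal
Conditions: Dess–Martin periodinane, NaHCO3, CH2Cl2, 0 °C; used crude at once
Reagents that add atoms: none
Why: Buffered Dess–Martin oxidation gives the α-alkoxy aldehyde without base, so the labile α-centre (C14) should not epimerise or move into conjugation.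

Step 6
Reactants: 7 but-3-yn-2-ol
Product: 8 but-3-yn-2-yl methanesulfonate
Conditions: MsCl, Et3N, CH2Cl2, −78 °C
Reagents that add atoms: methanesulfonyl chloride, CS(=O)(=O)Cl
Why: O-sulfonylation with retention at carbon activates the propargylic alcohol.

Step 7
Reactants: 8 but-3-yn-2-yl methanesulfonate
Product: 9 buta-1,2-dien-1-yl(tributyl)stannane
Conditions: Bu3SnH, LiN(i-Pr)2, THF, 0 °C; CuBr·SMe2, −78 °C; then 8
Reagents that add atoms: tributyltin hydride, CCCC[SnH](CCCC)CCCC
Why: Anti SN2' displacement of the propargylic mesylate by the stannylcuprate converts the central chirality of 8 into the axial chirality of the allene.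

Step 8
Reactants: 6 (S)-2-[(4-methoxybenzyl)oxy]-4-methylpent-3-enal; 9 buta-1,2-dien-1-yl(tributyl)stannane (antipode chosen for the (3R,4S,5S) product)
Product: 10 (3R,4S,5S)-5-[(4-methoxybenzyl)oxy]-3,7-dimethyloct-6-en-1-yn-4-ol
Conditions: MgBr2·OEt2, CH2Cl2, −23 °C
Reagents that add atoms: none
Why: Marshall propargylation (SE2' addition anti to tin): the allene sets C11 and the syn C11/C13 relation, and the MgBr2 chelate of the α-PMB-oxy aldehyde directs attack to give the syn C13/C14 relation (matched pair).

Step 9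
Reactants: 10 (3R,4S,5S)-5-[(4-methoxybenzyl)oxy]-3,7-dimethyloct-6-en-1-yn-4-ol
Product: 11 (3S,4S,5S)-2-iodo-5-[(4-methoxybenzyl)oxy]-3,7-dimethylocta-1,6-dien-4-ol
Conditions: Ni(dppp)Cl2 (3 mol%), i-Bu2AlH (2.3 equiv), THF, 0 °C → rt; then N-iodosuccinimide, 0 °C
Reagents that add atoms: N-iodosuccinimide, O=C1CCC(=O)N1I
Why: Nickel-catalysed α-selective (Markovnikov) hydroalumination of the terminal alkyne, after the first equivalent of hydride has taken the OH proton, followed by iodinolysis gives the 2-iodo-1-alkene; the stereotriad is not touched.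

Step 10
Reactants: 12 (Z)-3-methylpent-2-en-4-yn-1-ol
Product: 14 (Z)-3-methyl-5-(trimethylsilyl)pent-2-en-4-yn-1-ol, via bis-silylated enynol 13 (not isolated)
Conditions: EtMgBr (2.2 equiv), THF, 0 °C → rt; Me3SiCl (2.2 equiv); then 10% aq. citric acid
Reagents that add atoms: chlorotrimethylsilane, C[Si](C)(C)Cl
Why: Double deprotonation and silylation followed by selective hydrolysis of the labile O–Si bond masks the acidic alkyne C–H for the aza-enolate alkylation in step 13.

Step 11
Reactants: 14 (Z)-3-methyl-5-(trimethylsilyl)pent-2-en-4-yn-1-ol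
Product: 15 [(Z)-5-bromo-3-methylpent-3-en-1-yn-1-yl]trimethylsilane
Conditions: CBr4, PPh3, CH2Cl2, −20 °C
Reagents that add atoms: carbon tetrabromide, BrC(Br)(Br)Br
Why: Appel bromination (SN2 at the primary allylic carbon) under neutral, cold conditions keeps the Z-alkene.

Step 12
Reactants: 16 2,2-dimethyl-1,3-dioxan-5-one
Product: 17 2-(2,2-dimethyl-1,3-dioxan-5-ylidene)-1,1-dimethylhydrazine
Conditions: Me2NNH2, cyclohexane, reflux (water separator)
Reagents that add atoms: 1,1-dimethylhydrazine, CN(C)N
Why: Condensation to the N,N-dimethylhydrazone gives a ketone equivalent that can be C-alkylated cleanly, unlike the self-condensing dioxanone enolate.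

Step 13
Reactants: 17 2-(2,2-dimethyl-1,3-dioxan-5-ylidene)-1,1-dimethylhydrazine; 15 [(Z)-5-bromo-3-methylpent-3-en-1-yn-1-yl]trimethylsilane
Product: 19 2,2-dimethyl-4-[(Z)-3-methyl-5-(trimethylsilyl)pent-2-en-4-yn-1-yl]-1,3-dioxan-5-one, via alkylated hydrazone 18 (not isolated)
Conditions: LiN(i-Pr)2, THF, −78 °C; 15, −78 → −20 °C; then sat. aq. oxalic acid, Et2O, rt
Reagents that add atoms: water, O
Why: Hydrazone aza-enolate alkylation (SN2 at the allylic bromide, forming C9–C10) and mild two-phase hydrazone hydrolysis that spares the acetonide; the new centre is inconsequential.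

Step 14
Reactants: 19 2,2-dimethyl-4-[(Z)-3-methyl-5-(trimethylsilyl)pent-2-en-4-yn-1-yl]-1,3-dioxan-5-one
Product: 20 {2,2-dimethyl-4-[(Z)-3-methyl-5-(trimethylsilyl)pent-2-en-4-yn-1-yl]-4H-1,3-dioxin-5-yl}oxy(triisopropyl)silane
Conditions: i-Pr3SiOTf, Et3N, CH2Cl2, 0 °C → rt
Reagents that add atoms: triisopropylsilyl trifluoromethanesulfonate, CC(C)[Si](C(C)C)(C(C)C)OS(=O)(=O)C(F)(F)F
Why: Soft enolisation and O-silylation go towards the unsubstituted CH2 and give the 4-alkyl-5-silyloxy-4H-1,3-dioxin, the masked form of the silyloxyenal.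

Step 15
Reactants: 20 {2,2-dimethyl-4-[(Z)-3-methyl-5-(trimethylsilyl)pent-2-en-4-yn-1-yl]-4H-1,3-dioxin-5-yl}oxy(triisopropyl)silane; 11 (3S,4S,5S)-2-iodo-5-[(4-methoxybenzyl)oxy]-3,7-dimethylocta-1,6-dien-4-ol
Product: 22 dienynol dioxin (the C4-alkynylated 1-alkene formed from 11 and the alkyne of 20; dioxin and silyl enol ether intact), via terminal alkyne 21 (not isolated)
Conditions: K2CO3, MeOH, 0 °C; solvent exchange; then 11, Pd(PPh3)4 (5 mol%), CuI (10 mol%), Et3N, THF, rt
Reagents that add atoms: none
Why: Protodesilylation of the alkynylsilane and Sonogashira coupling with the 2-iodo-1-alkene form the C4–C5 bond; the Z-enyne, the silyl enol ether and the free C13 alcohol are inert at room temperature.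

Step 16
Reactants: 22 dienynol dioxin
Product: 23 (Z)-2-(triisopropylsilyloxy)-2-enal carrying the (Z)-enyne tether and the alkynol side chain
Conditions: toluene (base-washed glass), 110 °C
Reagents that add atoms: none
Why: Thermal retro-hetero-Diels–Alder reaction of the 4H-1,3-dioxin expels acetone and gives the (Z)-2-silyloxy-2-enal (alkyl group pseudo-equatorial in the transition state); the diene is still masked as an enyne, so no thermal Diels–Alder reaction can compete.

Step 17
Reactants: 23 (Z)-2-(triisopropylsilyloxy)-2-enal carrying the (Z)-enyne tether and the alkynol side chain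
Product: 25 tricyclic α-silyloxy ketone (trans-fused rings A/B, ring C as a 4,5-dihydrofuran with C4=C5), via dienol ether 24 (not isolated)
Conditions: Ph3PAuNTf2 (2 mol%), CH2Cl2, 0 °C; then 2,6-di-tert-butyl-4-methylpyridine (20 mol%), Sc(OTf)3 (10 mol%), −40 → 0 °C
Reagents that add atoms: none
Why: Ph3PAuNTf2 activates the C5≡C6 alkyne for anti 5-exo-dig attack of the C13 hydroxyl and gives the (Z)-2-alkylidene-3-methylenetetrahydrofuran 24 (ring C: O, C5, C4, C11, C13), whose s-cis-locked, electron-rich diene C3=C4–C5=C6 then adds to the Sc(OTf)3-bound (Z)-2-silyloxyenal, a 2-silyloxyallyl cation C10–C1–C2 with oxygen on C2, in a (4+3) cycloaddition that forms C6–C10 and C2–C3, after which the silyl group moves from the C1 oxygen to the C2 oxygen and frees the catalyst. The closest known reactions are the gold-catalysed cycloisomerisation of 4-alkyn-1-ols to 2-alkylidenetetrahydrofurans and the Lewis-acid-catalysed intramolecular (4+3) cyclisation of (Z)-2-(trialkylsilyloxy)-2-enals with a tethered diene, including the silyl-transfer variant with Sc(OTf)3. Ring A closes by 5-exo attack of the nucleophilic enol-ether carbon C6 on the enal β-carbon C10 through the cis-alkene tether C7=C8–C9, and ring B closes by bonding of C2 to C3 of the resulting vinyl oxocarbenium, either in the same asynchronous event or directly after it. The cis C11-methyl and C13 substituent of ring C cover one face of the diene, so the cation adds to the other face, which with the Z enol ether (C7 outside) fixes C6, while the Z-enal (C9 outside) and the extended transition state usual for a three-atom tether give the trans ring fusion and fix C10. C2 is drawn as expected from the W-shaped cation (silyloxy cis to C9), but its configuration is not relied upon because it is reset in steps 24 and 25. The step needs (4+3) rather than (4+2) closure and no acid-induced isomerisation of the dienol ether, which the oxygen-bearing cation termini C10 and C2, the hindered pyridine as proton scavenger and the low temperature should secure.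

Step 18
Reactants: 25 tricyclic α-silyloxy ketone
Product: 26 tricyclic exo-methylene enol ether
Conditions: Cp2TiMe2, toluene/THF, 65 °C, dark
Reagents that add atoms: dimethyltitanocene, [CH3-].[CH3-].[Ti+4].c1cc[cH-]c1.c1cc[cH-]c1
Why: Petasis methylenation through the non-basic titanium methylidene converts the hindered, epimerisable C1 ketone into the exocyclic alkene without touching C10, the enol ether or the PMB ether.

Step 19
Reactants: 26 tricyclic exo-methylene enol ether
Product: 27 C5 ketone with free C13 alcohol (ring C opened)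
Conditions: AcOH/THF/H2O (3:1:1), 0 °C → rt
Reagents that add atoms: water, O
Why: Acid-catalysed hydrolysis of the cyclic enol ether, in which kinetic protonation at C4 comes from the face opposite the neighbouring cis C11-methyl (also the axial direction on the cycloheptene chair) and sets C4, and the hemiketal then opens to the C5 ketone and the C13 alcohol.

Step 20
Reactants: 27 C5 ketone with free C13 alcohol
Product: 28 C13,C14-diol ketone
Conditions: DDQ, CH2Cl2/pH 7 phosphate buffer (10:1), 0 °C
Reagents that add atoms: none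
Why: Oxidative PMB cleavage in wet, buffered medium, where water traps the benzylic oxocarbenium before the neighbouring hydroxyl can; alkenes and the silyl ether are inert.

Step 21
Reactants: 28 C13,C14-diol ketone
Product: 29 C13,C14-diacetate ketone
Conditions: Ac2O, pyridine, DMAP (cat.), CH2Cl2, 0 °C → rt
Reagents that add atoms: acetic anhydride, CC(=O)OC(C)=O
Why: DMAP-catalysed acetylation of the two side-chain alcohols at a stage where C5 is a ketone and C2 is silylated, so the two ring oxygens cannot be acylated.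

Step 22
Reactants: 29 C13,C14-diacetate ketone
Product: 30 C5 alcohol, C2 silyl ether
Conditions: LiBH(s-Bu)3, THF, −78 °C; non-oxidative work-up
Reagents that add atoms: none
Why: The bulky hydride attacks the C5 carbonyl anti to the branched C4 side chain (the larger flanking group) and gives the alcohol cis to it, and the acetates survive at −78 °C.

Step 23
Reactants: 30 C5 alcohol, C2 silyl ether
Product: 31 2-epi diol (C2 epimer of the target)
Conditions: HF·pyridine, pyridine, THF, 0 °C → rt
Reagents that add atoms: none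
Why: Buffered fluoride cleavage of the secondary silyl ether without base, so the acetates neither migrate nor hydrolyse.

Step 24
Reactants: 31 2-epi diol
Product: 32 C2 enone (2-methylene ketone), C5 alcohol free
Conditions: activated MnO2 (excess), CH2Cl2, rt; used at once
Reagents that add atoms: none
Why: MnO2 oxidises only the allylic C2 alcohol (the C5 alcohol is not allylic) and thereby erases the C2 centre.

Step 25
Reactants: 32 C2 enone
Product: 33 CNP0423623.2 (target)
Conditions: (S)-2-methyl-CBS-oxazaborolidine (1.0 equiv), catecholborane, toluene, −78 °C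
Reagents that add atoms: none
Why: Corey–Bakshi–Shibata 1,2-reduction under reagent control, with the alkenyl carbon C1 as the large group and C3H2 as the small one, gives the (R)-alcohol at C2 (OH trans to C9); catecholborane leaves acetates and alkenes alone at this temperature.

## Compound list

1 | (R)-2,2-dimethyl-1,3-dioxolane-4-carbaldehyde | O=C[C@H]1COC(C)(C)O1 | starting material
2 | (S)-2,2-dimethyl-4-(2-methylprop-1-en-1-yl)-1,3-dioxolane | CC(C)=C[C@H]1COC(C)(C)O1 | intermediate
3 | (S)-4-methylpent-3-ene-1,2-diol | CC(C)=C[C@H](O)CO | intermediate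
4 | (4S)-2-(4-methoxyphenyl)-4-(2-methylprop-1-en-1-yl)-1,3-dioxolane (acetal epimers) | CC(C)=C[C@H]1COC(c2ccc(OC)cc2)O1 | intermediate
5 | (S)-2-[(4-methoxybenzyl)oxy]-4-methylpent-3-en-1-ol | OC[C@H](C=C(C)C)OCc1ccc(OC)cc1 | intermediate
6 | (S)-2-[(4-methoxybenzyl)oxy]-4-methylpent-3-enal | O=C[C@H](C=C(C)C)OCc1ccc(OC)cc1 | intermediate
7 | but-3-yn-2-ol (one enantiomer; 7–9 drawn without their configuration) | C#CC(C)O | starting material
8 | but-3-yn-2-yl methanesulfonate | C#CC(C)OS(C)(=O)=O | intermediate
9 | buta-1,2-dien-1-yl(tributyl)stannane | [H]C([Sn](CCCC)(CCCC)CCCC)=C=C([H])C | intermediate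
10 | (3R,4S,5S)-5-[(4-methoxybenzyl)oxy]-3,7-dimethyloct-6-en-1-yn-4-ol | C#C[C@@H](C)[C@H](O)[C@H](C=C(C)C)OCc1ccc(OC)cc1 | intermediate
11 | (3S,4S,5S)-2-iodo-5-[(4-methoxybenzyl)oxy]-3,7-dimethylocta-1,6-dien-4-ol | C=C(I)[C@@H](C)[C@H](O)[C@H](C=C(C)C)OCc1ccc(OC)cc1 | intermediate
12 | (Z)-3-methylpent-2-en-4-yn-1-ol | OC/C=C(C)\C#C | starting material
13 | trimethyl{[(Z)-3-methyl-5-(trimethylsilyl)pent-2-en-4-yn-1-yl]oxy}silane | C[Si](C)(C)OC/C=C(C)\C#C[Si](C)(C)C | intermediate
14 | (Z)-3-methyl-5-(trimethylsilyl)pent-2-en-4-yn-1-ol | OC/C=C(C)\C#C[Si](C)(C)C | intermediate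
15 | [(Z)-5-bromo-3-methylpent-3-en-1-yn-1-yl]trimethylsilane | BrC/C=C(C)\C#C[Si](C)(C)C | intermediate
16 | 2,2-dimethyl-1,3-dioxan-5-one | CC1(C)OCC(=O)CO1 | starting material
17 | 2-(2,2-dimethyl-1,3-dioxan-5-ylidene)-1,1-dimethylhydrazine | CC1(C)OCC(=NN(C)C)CO1 | intermediate
18 | N,N-dimethylhydrazone of 19 | CC1(C)OCC(=NN(C)C)C(C/C=C(C)\C#C[Si](C)(C)C)O1 | intermediate
19 | 2,2-dimethyl-4-[(Z)-3-methyl-5-(trimethylsilyl)pent-2-en-4-yn-1-yl]-1,3-dioxan-5-one | CC1(C)OCC(=O)C(C/C=C(C)\C#C[Si](C)(C)C)O1 | intermediate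
20 | {2,2-dimethyl-4-[(Z)-3-methyl-5-(trimethylsilyl)pent-2-en-4-yn-1-yl]-4H-1,3-dioxin-5-yl}oxy(triisopropyl)silane | CC1(C)OC=C(O[Si](C(C)C)(C(C)C)C(C)C)C(C/C=C(C)\C#C[Si](C)(C)C)O1 | intermediate
21 | terminal alkyne from 20 (C-desilylated) | CC1(C)OC=C(O[Si](C(C)C)(C(C)C)C(C)C)C(C/C=C(C)\C#C)O1 | intermediate
22 | dienynol dioxin: 5-silyloxy-4H-1,3-dioxin carrying at its C4 the (Z)-3-methylpent-2-en-4-ynyl chain, alkyne joined to C4 of the 1-alkene of the side-chain stereotriad | CC1(C)OC=C(O[Si](C(C)C)(C(C)C)C(C)C)C(C/C=C(C)\C#CC(=C)[C@@H](C)[C@H](O)[C@H](C=C(C)C)OCc2ccc(OC)cc2)O1 | intermediate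
23 | (Z)-2-(triisopropylsilyloxy)-2-enal with (Z)-C7=C8, C5≡C6, C4=CH2, free C13–OH and C14–OPMB | O=C/C(O[Si](C(C)C)(C(C)C)C(C)C)=C/C/C=C(C)\C#CC(=C)[C@@H](C)[C@H](O)[C@H](C=C(C)C)OCc1ccc(OC)cc1 | intermediate
24 | dienol ether: (Z)-2-alkylidene-3-methylenetetrahydrofuran (cis 4-methyl and 5-substituent) tethered to the (Z)-2-silyloxyenal | O=C/C(O[Si](C(C)C)(C(C)C)C(C)C)=C/C/C=C(C)\C=C1/O[C@H]([C@H](C=C(C)C)OCc2ccc(OC)cc2)[C@H](C)C1=C | intermediate
25 | tricyclic α-silyloxy ketone: C1 ketone, C2–OSi(i-Pr)3 cis to C9, trans-fused rings A/B, ring C as 4,5-dihydrofuran (C4=C5, O on C5 and C13) | O=C1[C@@H](O[Si](C(C)C)(C(C)C)C(C)C)CC3=C(O[C@@H]([C@@H]3C)[C@H](C=C(C)C)OCc4ccc(OC)cc4)[C@@H]2C(C)=CC[C@@H]12 | intermediate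
26 | tricyclic exo-methylene enol ether (C1=CH2; otherwise as 25) | C=C1[C@@H](O[Si](C(C)C)(C(C)C)C(C)C)CC3=C(O[C@@H]([C@@H]3C)[C@H](C=C(C)C)OCc4ccc(OC)cc4)[C@@H]2C(C)=CC[C@@H]12 | intermediate
27 | C5 ketone, C13–OH, C14–OPMB, C2–OSi(i-Pr)3 | C=C1[C@@H](O[Si](C(C)C)(C(C)C)C(C)C)C[C@@H]([C@@H](C)[C@H](O)[C@H](C=C(C)C)OCc3ccc(OC)cc3)C(=O)[C@@H]2C(C)=CC[C@@H]12 | intermediate
28 | C5 ketone, C13,C14-diol, C2–OSi(i-Pr)3 | C=C1[C@@H](O[Si](C(C)C)(C(C)C)C(C)C)C[C@@H]([C@@H](C)[C@H](O)[C@H](C=C(C)C)O)C(=O)[C@@H]2C(C)=CC[C@@H]12 | intermediate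
29 | C5 ketone, C13,C14-diacetate, C2–OSi(i-Pr)3 | C=C1[C@@H](O[Si](C(C)C)(C(C)C)C(C)C)C[C@@H]([C@@H](C)[C@H](OC(C)=O)[C@H](C=C(C)C)OC(C)=O)C(=O)[C@@H]2C(C)=CC[C@@H]12 | intermediate
30 | C5 alcohol, C13,C14-diacetate, C2–OSi(i-Pr)3 | C=C1[C@@H](O[Si](C(C)C)(C(C)C)C(C)C)C[C@@H]([C@@H](C)[C@H](OC(C)=O)[C@H](C=C(C)C)OC(C)=O)[C@@H](O)[C@@H]2C(C)=CC[C@@H]12 | intermediate
31 | 2-epi diol (C2 epimer of the target) | C=C1[C@@H](O)C[C@@H]([C@@H](C)[C@H](OC(C)=O)[C@H](C=C(C)C)OC(C)=O)[C@@H](O)[C@@H]2C(C)=CC[C@@H]12 | intermediate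
32 | C2 enone (1-methylene-2-oxo), C5 alcohol, diacetate | C=C1C(=O)C[C@@H]([C@@H](C)[C@H](OC(C)=O)[C@H](C=C(C)C)OC(C)=O)[C@@H](O)[C@@H]2C(C)=CC[C@@H]12 | intermediate
33 | CNP0423623.2 | C=C1[C@H](O)C[C@@H]([C@@H](C)[C@H](OC(C)=O)[C@H](C=C(C)C)OC(C)=O)[C@@H](O)[C@@H]2C(C)=CC[C@@H]12 | target

## Step count and risks

Total step count: 25. Longest linear sequence: 18 steps (steps 1–5, 8, 9, 15–25, from compound 1).

Steps most likely to fail:

1. Step 17. The free enal may close by a (4+2) pathway, the dienol ether may isomerise under acid before it cyclises, or the trans ring fusion may form with low selectivity. Fallback: set out from 22 and keep the three-carbon unit masked. Gold-catalysed cycloisomerisation of 22 (Ph3PAuNTf2, CH2Cl2, 0 °C) should give the dienol ether dioxin F1. Me3SiOTf (cat.) with 2,6-di-tert-butylpyridine at −78 °C then ionises the allylic C–O bond of the 4H-1,3-dioxin (a vinylogous acetal, Ferrier-type). This gives an alkoxy-substituted 2-silyloxyallyl cation, as in acetal-derived oxyallyl-cation (4+3) cycloadditions, at a temperature where no free enal is present. Loss of acetone and silyl transfer return the route to 25.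

2. Step 19. Protonation at C4 may take place from the wrong face, giving the C4 epimer. Fallback: switch from kinetic to thermodynamic control. From 26 the hydrolysis would then give the C4 epimer of 27 F2. F2 is equilibrated through its enol with DBU in CH2Cl2 at rt to 27, in which the C4 side chain and C7 are trans and both pseudo-equatorial on the cycloheptanone. The exposure must be short because C6 is also enolisable.

3. Step 22. Hydride may be delivered to the wrong face of the C5 carbonyl. Fallback: from 29 reduce under electron-transfer, thermodynamic control with SmI2 in THF/i-PrOH, where protonation of the ketyl gives the more stable alcohol, complementary to the kinetic bulky-hydride result. This returns to 30 and makes no new compound (F0).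

## Further compounds

F1 | step 17 | dienol ether dioxin: (Z)-2-alkylidene-3-methylenetetrahydrofuran tethered to the intact 5-silyloxy-4H-1,3-dioxin | CC1(C)OC=C(O[Si](C(C)C)(C(C)C)C(C)C)C(C/C=C(C)\C=C2/O[C@H]([C@H](C=C(C)C)OCc3ccc(OC)cc3)[C@H](C)C2=C)O1
F2 | step 19 | C4 epimer of 27 | C=C1[C@@H](O[Si](C(C)C)(C(C)C)C(C)C)C[C@H]([C@@H](C)[C@H](O)[C@H](C=C(C)C)OCc3ccc(OC)cc3)C(=O)[C@@H]2C(C)=CC[C@@H]12
F0 | step 22 | none | none
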